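The data are simulated with made-up constants, noise included.

Take a small charge, 0.80 M of electrophile, against 1.40 M to 2.40 M of protonated nucleophile. The electrophile is the limiting reagent, so keep the books in percent of it.

in all of them: electrophile 0.80 M; gas 150 mM (held)
- dusk: protonated nucleophile 2.1 M; run made earlier
- summer: protonated nucleophile 2.8 M; run made earlier
- elm: protonated nucleophile 1.40 M; time 20 h
- maple: protonated nucleophile 1.90 M; time 20 h
- oak: protonated nucleophile 2.40 M; time 20 h

- dusk (time / h: electrophile / %, target / %): 1.00: 89.3, 9.8; 2.00: 84.9, 15.4; 3.00: 79.8, 19.5; 5.00: 72.5, 25.8; 8.00: 66.1, 31.9; 15.0: 52.3, 40.7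
- summer (time / h: electrophile / %, target / %): 1.00: 87.8, 12.1; 2.50: 79.2, 20.6; 5.00: 69.7, 27.9; 8.00: 61.7, 36.4; 10.0: 56.7, 40.0; 15.0: 48.0, 47.4

(each reading ± 0.5 percentage points)

- the numbers in the tables scatter by 0.5 percentage points (one standard deviation)
- at the start none of the gas is in solution

* part of the electrophile that has reacted at the end, elm
* part of the electrophile that has reacted at the end, maple
* part of the electrophile that has reacted at the end, oak
* what raising the concentration of protonated nucleophile from its lowest to its highest value here does to the part of the electrophile that has reacted (changes below 5 percentage points count as none) (it rises / it falls / no change)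

Open the ledger at the last reading of the dusk run, 15.0 h: 52.3 % stands as electrophile, 40.7 % as target, and 7 percentage points has no column. The summer run leaves a gap of 4.6 points, still larger than the scatter. Enter the gap as an unread entry, and reckon from the electrophile line, which counts it as reacted.

Now square the part reacted and divide by the hours and by the charge of protonated nucleophile. Dusk gives 0.00722 M⁻¹ h⁻¹ at its last reading and 0.00720 M⁻¹ h⁻¹ at 5.00 h, so these two readings of the figure agree. Summer gives 0.00644 M⁻¹ h⁻¹. Replace both by their mean, 0.00683 M⁻¹ h⁻¹, and call it the square-law constant, the square of the part reacted per hour and per molar of protonated nucleophile.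

My reckoning is the root of constant times hours times charge: 43.7 % for elm, 50.9 % for maple, 57.3 % for oak. Check what the mean costs: dusk's value alone lifts elm by 1.2 points, and elm lies below both runs in charge. The rise from elm to oak is 14 points, above the margin.

The forecast reads the same curves: “Conversion grows roughly as the square root of time”. It gives 48 %, 52.5 % and 56 %, and says it rises. At elm it stands 4.3 points above my reckoning.

The flasks give 45.4 % for elm, 51.3 % for maple and 56.0 % for oak: it rises, by 11 points.

    acid set free + free base ⇌ salt of the base, settled at all times (K = 1.42 × 10⁵ M⁻¹)
    electrophile + target → side product (k = 0.0126 M⁻¹ h⁻¹)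
    electrophile + nucleophile → acid set free + target (k = 1.42 M⁻¹ h⁻¹)
    nucleophile + acid set free ⇌ protonated nucleophile, settled at all times (K = 171 M⁻¹)
    gas ⇌ free base, rate k5*(csat - [free base]) (kL = 0.0425 h⁻¹)

In oak the unread entry gets its name, side product: at 20.0 h that flask holds 44.0 % electrophile, 48.1 % target and 7.94 % side product, and the books close. Put the square-law constant back: oak returns 0.00654 M⁻¹ h⁻¹ and elm 0.00736 M⁻¹ h⁻¹, against 0.00683 M⁻¹ h⁻¹. Give oak 0.60 M of protonated nucleophile instead, all other charges and the time held: the square law says 28.6 %, and in that neighbour flask 31.3 % of the electrophile has reacted.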